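**Retrosynthetic overview**
- The ring-A acetoxy enone is made last: α'-acetoxylation of the enone, which comes from a silyl enol ether carried through the whole route.
- The C2 benzoate and the butenolide come from two catalyst-controlled ketone reductions of a ten-membered diketo ester.
- Key step: the ten-membered ring and its (5Z)-alkene are made by a three-carbon ring expansion of a seven-membered cyclic 1,3-diketone (vinyl radical adds to C7=O, then the ring-fusion bond C3–C7 breaks).
- The seven-membered diketone comes from intramolecular C-acylation of a methyl ketone by a dialkylmaleic anhydride, itself made from the ring-A aldehyde, citraconic anhydride and PPh3.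
- Ring A (C1, C10) comes from an enantioselective Diels–Alder reaction; ring order: six-membered ring A, seven-membered ring, ten-membered ring, butenolide.

Assumption: briarane numbering is used (C1 quaternary with Me-15, C2 OBz, C5(Me-16)=C6, C7 lactone CH–O, C8=C17(Me-19)–C18(=O)O, C10 ring-fusion CH, C11(Me-20)=C12, C13 C=O, C14 OAc), β is the face of Me-15, TBS is tert-butyldimethylsilyl, and each chiral catalyst antipode named is the one the usual model predicts for the drawn sense.

**Step 1**
Reactants: 1 2,3-dimethylfuran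
Product: 3 (E)-3-methyl-4-oxopent-2-enal, via (Z)-3-methyl-4-oxopent-2-enal 2 (not isolated)
Conditions: NBS, NaHCO3, acetone/H2O (10:1), −20 °C; then pyridine (cat.), 25 °C
Reagents that add atoms: water, O
Why: Oxidative ring opening of the furan (bromination at the free α-carbon, hydration, loss of HBr) gives the cis 4-oxo-enal 2, which pyridine isomerises to the more stable trans isomer 3.

**Step 2**
Reactants: 4 (E)-pent-3-en-2-one
Product: 5 tert-butyl(dimethyl)[(3E)-penta-1,3-dien-2-yloxy]silane
Conditions: TBSOTf, Et3N, Et2O, 0 °C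
Reagents that add atoms: tert-butyldimethylsilyl trifluoromethanesulfonate, CC(C)(C)[Si](C)(C)OS(=O)(=O)C(F)(F)F
Why: Soft enolisation and O-silylation on the methyl side of the ketone gives the 2-silyloxydiene and leaves the (E)-alkene untouched.

**Step 3**
Reactants: 3 (E)-3-methyl-4-oxopent-2-enal; 5 tert-butyl(dimethyl)[(3E)-penta-1,3-dien-2-yloxy]silane
Product: 6 (1R,2R,6R)-6-acetyl-4-(tert-butyldimethylsilyloxy)-2,6-dimethylcyclohex-3-ene-1-carbaldehyde
Conditions: (S)-o-tolyl-CBS oxazaborolidine (20 mol %), Tf2NH (18 mol %), CH2Cl2, −78 °C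
Reagents that add atoms: none
Why: Catalytic enantioselective Diels–Alder reaction in which the boron catalyst binds the formyl group, so the siloxy carbon ends para to the formyl-bearing C10; the (E)-dienophile fixes Me-15 cis to the C10 formyl group, the chiral oxazaborolidinium sets C1 and C10 absolutely, and the endo C11 methyl centre is temporary (lost in step 14).

**Step 4**
Reactants: 6 (1R,2R,6R)-6-acetyl-4-(tert-butyldimethylsilyloxy)-2,6-dimethylcyclohex-3-ene-1-carbaldehyde; 7 citraconic anhydride (3-methylfuran-2,5-dione)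
Product: 10 3-{[(1R,2S,6R)-6-acetyl-4-(tert-butyldimethylsilyloxy)-2,6-dimethylcyclohex-3-en-1-yl]methyl}-4-methylfuran-2,5-dione, via phosphorus ylide 8 (not isolated), via alkylidenesuccinic anhydride 9 (not isolated)
Conditions: 7, PPh3, PhMe, 25 °C; add 6, 80 °C; then Et3N, 25 °C
Reagents that add atoms: none
Why: Wittig olefination of the aldehyde (the ketone does not react) by the stabilised ylide 8 gives the exocyclic alkylidene 9, and Et3N moves the double bond into the ring to the more stable dialkylmaleic anhydride, which turns C9 into CH2 without a deoxygenation step.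

**Step 5**
Reactants: 10 3-{[(1R,2S,6R)-6-acetyl-4-(tert-butyldimethylsilyloxy)-2,6-dimethylcyclohex-3-en-1-yl]methyl}-4-methylfuran-2,5-dione
Product: 11 seven-membered diketo acid, (2Z)-2-[3-(tert-butyldimethylsilyloxy)-1,4a-dimethyl-5,7-dioxo-1,4,4a,5,6,7,9,9a-octahydro-8H-benzo[7]annulen-8-ylidene]propanoic acid (trans ring fusion; ring-A centres as in 6; C2 and C7 ketones with C3H2 between them)
Conditions: MgBr2·OEt2, i-Pr2NEt, CH2Cl2 (5 mM), 25 °C; pH 5 buffer
Reagents that add atoms: none
Why: Intramolecular Claisen-type C-acylation under soft enolisation, the magnesium enolate of the methyl ketone attacking the nearer anhydride carbonyl C7 (seven-membered closure against eight for C18) and the magnesium β-diketonate acting as the sink; the cis acid geometry is inherited from the anhydride.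

**Step 6**
Reactants: 11 seven-membered diketo acid
Product: 12 methyl ester of 11, methyl (2Z)-2-[3-(tert-butyldimethylsilyloxy)-1,4a-dimethyl-5,7-dioxo-1,4,4a,5,6,7,9,9a-octahydro-8H-benzo[7]annulen-8-ylidene]propanoate
Conditions: TMSCHN2, MeOH/PhMe (1:4), 0 °C
Reagents that add atoms: (trimethylsilyl)diazomethane, C[Si](C)(C)C=[N+]=[N-]
Why: Chemoselective esterification of the carboxylic acid with the diazoalkane locks the open keto ester form and leaves the less acidic diketone alone.

**Step 7**
Reactants: 13 prop-2-yn-1-ol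
Product: 15 (Z)-3-iodo-2-methylprop-2-en-1-ol, via vinylmagnesium chelate 14 (not isolated)
Conditions: MeMgBr (2.2 equiv), CuI (10 mol %), THF, −10 → 25 °C; then I2, −78 °C
Reagents that add atoms: methylmagnesium bromide, C[Mg]Br; iodine, [I][I]
Why: Copper-catalysed anti-carbomagnesiation of the propargylic alkoxide through the five-membered chelate 14 puts the methyl on C2 and magnesium cis to CH2O, and iodinolysis with retention gives the (Z)-iodoalkenol.

**Step 8**
Reactants: 15 (Z)-3-iodo-2-methylprop-2-en-1-ol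
Product: 16 (Z)-3-bromo-1-iodo-2-methylprop-1-ene
Conditions: CBr4, PPh3, CH2Cl2, 0 °C
Reagents that add atoms: carbon tetrabromide, BrC(Br)(Br)Br
Why: Appel bromination converts the allylic alcohol into the bromide under neutral conditions without touching the vinyl iodide or its geometry.

**Step 9**
Reactants: 12 methyl ester of 11; 16 (Z)-3-bromo-1-iodo-2-methylprop-1-ene
Product: 17 C3-allylated diketo ester, 12 carrying a (Z)-3-iodo-2-methylprop-2-enyl group on C3, the CH between the two ketones (both C3 epimers)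
Conditions: K2CO3, acetone, 25 °C
Reagents that add atoms: none
Why: SN2 C-alkylation of the soft potassium enolate of the 1,3-diketone (the most acidic site) by the allylic bromide brings in C4–C6 with Me-16; the new C3 centre is erased in step 10.

**Step 10**
Reactants: 17 C3-allylated diketo ester
Product: 18 ten-membered diketo ester, methyl (2Z)-propanoate on the exocyclic C8=C17 of the trans-fused bicyclo[8.4.0] core with C2=O, C7=O, (5Z)-C5(Me)=C6, C12=C13–OTBS, Me-15 β, Me-20 β, H-10 α
Conditions: Bu3SnH (1.3 equiv, slow addition), AIBN (cat.), PhH (5 mM), 80 °C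
Reagents that add atoms: none
Why: Proposed new method: a three-carbon radical ring expansion in which Bu3Sn• abstracts iodine, the (Z)-vinyl radical adds 5-exo to the C7 carbonyl carbon (C2 is neopentyl and more shielded), and the resulting bicyclic cyclopentenyloxy radical cleaves the ring-fusion C3–C7 bond because this gives the C2-stabilised α-keto radical at C3 and a doubly conjugated C7 ketone, Bu3SnH then delivering H to C3; the five-membered transition state fixes the (5Z)-alkene, and the closest known reaction is the Dowd–Beckwith ring expansion of 2-(haloalkyl) β-keto esters by alkyl radicals, not yet shown for a vinyl radical on an enolisable cyclic 1,3-diketone.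

**Step 11**
Reactants: 18 ten-membered diketo ester
Product: 20 (5Z,7R)-13-(tert-butyldimethylsilyloxy)-2-oxobriara-5,8(17),12-trien-18,7-olide, via hydroxy ester 19 (not isolated)
Conditions: (S)-Me-CBS (20 mol %), catecholborane, PhMe, −78 °C; SiO2
Reagents that add atoms: none
Why: Corey–Bakshi–Shibata 1,2-reduction of the more reactive cross-conjugated C7 ketone, where the α-branched C8 alkenyl group is the large substituent and the (S)-catalyst gives the 7R alcohol 19, which lactonises at once onto the cis ester to the butenolide.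

**Step 12**
Reactants: 20 (5Z,7R)-13-(tert-butyldimethylsilyloxy)-2-oxobriara-5,8(17),12-trien-18,7-olide
Product: 21 (2S,5Z,7R)-2-hydroxy-13-(tert-butyldimethylsilyloxy)briara-5,8(17),12-trien-18,7-olide
Conditions: (R)-Me-CBS (50 mol %), catecholborane, PhMe, −20 → 0 °C
Reagents that add atoms: none
Why: Second Corey–Bakshi–Shibata reduction, now of the hindered C2 ketone with quaternary C1 as the large group, so the (R)-catalyst gives the 2S alcohol; catecholborane leaves the butenolide, the alkenes and the silyl enol ether alone.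

**Step 13**
Reactants: 21 (2S,5Z,7R)-2-hydroxy-13-(tert-butyldimethylsilyloxy)briara-5,8(17),12-trien-18,7-olide
Product: 22 (2S,5Z,7R)-2-benzoyloxy-13-(tert-butyldimethylsilyloxy)briara-5,8(17),12-trien-18,7-olide
Conditions: BzCl, Et3N, DMAP (cat.), CH2Cl2, 40 °C
Reagents that add atoms: benzoyl chloride, O=C(Cl)c1ccccc1
Why: DMAP-catalysed acylation of the only free hydroxyl gives the benzoate with retention at C2.

**Step 14**
Reactants: 22 (2S,5Z,7R)-2-benzoyloxy-13-(tert-butyldimethylsilyloxy)briara-5,8(17),12-trien-18,7-olide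
Product: 23 (2S,5Z,7R)-2-benzoyloxy-13-oxobriara-5,8(17),11-trien-18,7-olide
Conditions: Pd(OAc)2 (1.1 equiv), MeCN, 40 °C
Reagents that add atoms: none
Why: Saegusa–Ito oxidation, palladation of the silyl enol ether at C12 followed by syn β-hydride elimination of H-11, gives the C11=C12 enone regiospecifically and removes the temporary C11 centre.

**Step 15**
Reactants: 23 (2S,5Z,7R)-2-benzoyloxy-13-oxobriara-5,8(17),11-trien-18,7-olide
Product: 24 target, (1R,2S,5Z,7R,10R,14S)-14-acetoxy-2-benzoyloxy-13-oxobriara-5,8(17),11-trien-18,7-olide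
Conditions: Mn(OAc)3·2H2O, PhH, reflux
Reagents that add atoms: manganese triacetate dihydrate, CC(=O)[O-].CC(=O)[O-].CC(=O)[O-].[Mn+3].O.O
Why: Mn(OAc)3 α'-acetoxylation of the enone through the manganese enolate and α-keto radical at C14, the only α' position, with acetate delivered axially anti to the axial Me-15 to give the 14S acetate, as known for isophorone-type enones.

**Compound list**
1 | 2,3-dimethylfuran | Cc1occc1C | starting material
2 | (Z)-3-methyl-4-oxopent-2-enal | CC(=O)/C(C)=C\C=O | intermediate
3 | (E)-3-methyl-4-oxopent-2-enal | CC(=O)/C(C)=C/C=O | intermediate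
4 | (E)-pent-3-en-2-one | C/C=C/C(C)=O | starting material
5 | tert-butyl(dimethyl)[(3E)-penta-1,3-dien-2-yloxy]silane | C/C=C/C(=C)O[Si](C)(C)C(C)(C)C | intermediate
6 | (1R,2R,6R)-6-acetyl-4-(tert-butyldimethylsilyloxy)-2,6-dimethylcyclohex-3-ene-1-carbaldehyde | CC(=O)[C@]1(C)CC(O[Si](C)(C)C(C)(C)C)=C[C@@H](C)[C@H]1C=O | intermediate
7 | citraconic anhydride (3-methylfuran-2,5-dione) | CC1=CC(=O)OC1=O | starting material
8 | phosphorus ylide, 3-methyl-4-(triphenyl-λ5-phosphanylidene)oxolane-2,5-dione | CC1C(=O)OC(=O)C1=P(c1ccccc1)(c1ccccc1)c1ccccc1 | intermediate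
9 | alkylidenesuccinic anhydride, (E)-3-{[(1S,2S,6R)-6-acetyl-4-(tert-butyldimethylsilyloxy)-2,6-dimethylcyclohex-3-en-1-yl]methylidene}-4-methyloxolane-2,5-dione | CC(=O)[C@]1(C)CC(O[Si](C)(C)C(C)(C)C)=C[C@@H](C)[C@H]1/C=C2/C(=O)OC(=O)C2C | intermediate
10 | 3-{[(1R,2S,6R)-6-acetyl-4-(tert-butyldimethylsilyloxy)-2,6-dimethylcyclohex-3-en-1-yl]methyl}-4-methylfuran-2,5-dione | CC(=O)[C@]1(C)CC(O[Si](C)(C)C(C)(C)C)=C[C@@H](C)[C@H]1CC2=C(C)C(=O)OC2=O | intermediate
11 | seven-membered diketo acid, (2Z)-2-[3-(tert-butyldimethylsilyloxy)-1,4a-dimethyl-5,7-dioxo-1,4,4a,5,6,7,9,9a-octahydro-8H-benzo[7]annulen-8-ylidene]propanoic acid, trans-fused, ring-A centres as in 6 | OC(=O)/C(C)=C1/C[C@@H]2[C@H](C)C=C(O[Si](C)(C)C(C)(C)C)C[C@@]2(C)C(=O)CC1=O | intermediate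
12 | methyl ester of 11 | COC(=O)/C(C)=C1/C[C@@H]2[C@H](C)C=C(O[Si](C)(C)C(C)(C)C)C[C@@]2(C)C(=O)CC1=O | intermediate
13 | prop-2-yn-1-ol | C#CCO | starting material
14 | vinylmagnesium chelate, bromomagnesium (Z)-3-(bromomagnesio)-2-methylprop-2-en-1-olate | Br[Mg]OC/C(C)=C\[Mg]Br | intermediate
15 | (Z)-3-iodo-2-methylprop-2-en-1-ol | OC/C(C)=C\I | intermediate
16 | (Z)-3-bromo-1-iodo-2-methylprop-1-ene | BrC/C(C)=C\I | intermediate
17 | C3-allylated diketo ester, 12 with a (Z)-3-iodo-2-methylprop-2-enyl group on C3 (both C3 epimers) | COC(=O)/C(C)=C1/C[C@@H]2[C@H](C)C=C(O[Si](C)(C)C(C)(C)C)C[C@@]2(C)C(=O)C(C/C(C)=C\I)C1=O | intermediate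
18 | ten-membered diketo ester (C2=O, C7=O, (5Z)-C5(Me)=C6, exocyclic (Z)-C8=C17(Me)CO2Me, C12=C13–OTBS, trans ring fusion) | COC(=O)/C(C)=C1/C[C@@H]2[C@H](C)C=C(O[Si](C)(C)C(C)(C)C)C[C@@]2(C)C(=O)CC/C(C)=C\C1=O | intermediate
19 | hydroxy ester, (7R)-7-hydroxy compound from 18 with the ester still open | COC(=O)/C(C)=C1/C[C@@H]2[C@H](C)C=C(O[Si](C)(C)C(C)(C)C)C[C@@]2(C)C(=O)CC/C(C)=C\[C@H]1O | intermediate
20 | (5Z,7R)-13-(tert-butyldimethylsilyloxy)-2-oxobriara-5,8(17),12-trien-18,7-olide | C1C(O[Si](C)(C)C(C)(C)C)=C[C@@H](C)[C@H]2CC3=C(C)C(=O)O[C@@H]3/C=C(/C)CCC(=O)[C@@]21C | intermediate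
21 | (2S,5Z,7R)-2-hydroxy-13-(tert-butyldimethylsilyloxy)briara-5,8(17),12-trien-18,7-olide | C1C(O[Si](C)(C)C(C)(C)C)=C[C@@H](C)[C@H]2CC3=C(C)C(=O)O[C@@H]3/C=C(/C)CC[C@H](O)[C@@]21C | intermediate
22 | (2S,5Z,7R)-2-benzoyloxy-13-(tert-butyldimethylsilyloxy)briara-5,8(17),12-trien-18,7-olide | C1C(O[Si](C)(C)C(C)(C)C)=C[C@@H](C)[C@H]2CC3=C(C)C(=O)O[C@@H]3/C=C(/C)CC[C@H](OC(=O)c3ccccc3)[C@@]21C | intermediate
23 | (2S,5Z,7R)-2-benzoyloxy-13-oxobriara-5,8(17),11-trien-18,7-olide | C1C(=O)C=C(C)[C@H]2CC3=C(C)C(=O)O[C@@H]3/C=C(/C)CC[C@H](OC(=O)c3ccccc3)[C@@]21C | intermediate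
24 | (1R,2S,5Z,7R,10R,14S)-14-acetoxy-2-benzoyloxy-13-oxobriara-5,8(17),11-trien-18,7-olide (CNP0194180.3) | CC(=O)O[C@@H]1C(=O)C=C(C)[C@H]2CC3=C(C)C(=O)O[C@@H]3/C=C(/C)CC[C@H](OC(=O)c3ccccc3)[C@@]21C | target

**Totals**
Total step count: 15.
Longest linear sequence: 12 steps (1, 3, 4, 5, 6, 9, 10, 11, 12, 13, 14, 15).

**Steps most likely to fail**

Step 10 (the new ring expansion). The vinyl radical may be reduced before it cyclises, may attack the C2 carbonyl, or may add 6-exo to C8 of the alkylidene ester. The fallback uses known chemistry, sets out from 17 and comes back at 18. An intramolecular Nozaki–Hiyama–Kishi addition of the vinyl iodide to the C7 ketone (CrCl2, NiCl2 2 mol %, DMSO, 25 °C) gives the bicyclic cyclopentenol F1, a tertiary β-hydroxy ketone. DBU in MeCN then cleaves its C3–C7 bond by retro-aldol fragmentation to 18.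

Step 3 (Diels–Alder). The ketone rather than the formyl group may steer the orientation, the aldehyde may undergo Mukaiyama aldol addition, or the enantioselectivity may be low. The fallback sets out from 3 and 5 and comes back at 6. The cycloaddition is run with achiral Me2AlCl (CH2Cl2, −78 °C) to give racemic material, that is 6 together with its mirror image ent-6 F2. The two are separated by preparative chromatography on a chiral stationary phase before step 4.

Step 5 (seven-membered ring closure). Intermolecular acylation, deprotonation of the anhydride γ-positions or loss of the silyl enol ether may intervene. The fallback sets out from 10 and comes back at 12, so step 6 falls away. MeOH and DMAP open the anhydride to the half ester with the free C7 acid F3 and the half ester with the free C18 acid F4. TMSCHN2 converts both into the one dimethyl maleate F5. A Dieckmann-type Claisen condensation (NaHMDS, THF, −78 → 0 °C) of the methyl ketone onto the nearer ester then gives 12.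

**Further compounds**
F1 | step 10 | bicyclic cyclopentenol from 17 (C6–C7 bond formed, tertiary C7–OH, C3–C7 bond intact, no iodine) | COC(=O)/C(C)=C1/C[C@@H]2[C@H](C)C=C(O[Si](C)(C)C(C)(C)C)C[C@@]2(C)C(=O)C3CC(C)=CC13O
F2 | step 3 | ent-6, (1S,2S,6S)-6-acetyl-4-(tert-butyldimethylsilyloxy)-2,6-dimethylcyclohex-3-ene-1-carbaldehyde | CC(=O)[C@@]1(C)CC(O[Si](C)(C)C(C)(C)C)=C[C@H](C)[C@@H]1C=O
F3 | step 5 | half ester from 10 with C7 carboxylic acid and C18 methyl ester on the (Z)-alkene | CC(=O)[C@]1(C)CC(O[Si](C)(C)C(C)(C)C)=C[C@@H](C)[C@H]1C/C(C(=O)O)=C(\C)C(=O)OC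
F4 | step 5 | half ester from 10 with C7 methyl ester and C18 carboxylic acid on the (Z)-alkene | CC(=O)[C@]1(C)CC(O[Si](C)(C)C(C)(C)C)=C[C@@H](C)[C@H]1C/C(C(=O)OC)=C(\C)C(=O)O
F5 | step 5 | dimethyl (Z)-maleate from 10 (both carboxyls as methyl esters) | CC(=O)[C@]1(C)CC(O[Si](C)(C)C(C)(C)C)=C[C@@H](C)[C@H]1C/C(C(=O)OC)=C(\C)C(=O)OC
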